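**Plan**
- Cuts, in eudesmane numbering (C3 ester carbon, C4 methyl carbinol, C5/C10 ring fusion, C7 carbinol, C8 ketone, C11 hydroxyisopropyl carbon): first the C3–O acyl bond, then the two C–O bonds of the 3α,4α-diol (back to a Δ3 olefin), then C7–C8 of ring B, then C5–C6 and C10–C9.
- Enabling feature: in ring B the C8 ketone sits next to the tertiary carbinol C7 that carries C11. This acyloin is the adduct of a C8 acyl anion and a C7 ketone.
- Forward order: ring A comes from 2-methylcyclohexane-1,3-dione. The C9 arm goes onto C10 by decarboxylative allylation and the C6–C7–C11 arm onto C5 by a ketal Claisen rearrangement. Ring B closes by a carbene-catalysed crossed benzoin reaction, and the oxirane arrives ready-made with the acid.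
- Stereochemistry: C10 from Pd2(dba)3/(R)-t-BuPHOX. A temporary 3β-carbinol from CBS reduction is relayed suprafacially to C5. C7 comes from a chair transition state with the large group equatorial, C3 and C4 from osmylation anti to the axial C10 methyl group, and C2'/C3' from Sharpless epoxidation with D-(−)-tartrate.

Key step: step 11

Remark: α is the face opposite the C10 methyl group; the sense of induction of t-BuPHOX and of the CBS catalyst is assumed to follow the parent cases (2-allyl-2-methylcyclohexanone, α-substituted cyclohexenones); species bound to a catalyst inside a catalytic cycle are described in the Why lines and carry no number.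

**Step 1**
Reactants: 1 2-methylcyclohexane-1,3-dione
Product: 2 3-isobutoxy-2-methylcyclohex-2-en-1-one
Conditions: i-BuOH, p-TsOH·H2O (cat.), toluene, reflux, Dean–Stark trap
Reagents that add atoms: isobutanol, CC(C)CO
Why: Acid-catalysed vinylogous esterification of a cyclic 1,3-dione with azeotropic removal of water is a routine condensation, and the symmetry of 1 allows only one product.

**Step 2**
Reactants: 2 3-isobutoxy-2-methylcyclohex-2-en-1-one; 3 allyl chloroformate
Product: 4 allyl 4-isobutoxy-3-methyl-2-oxocyclohex-3-ene-1-carboxylate (racemic)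
Conditions: LiN(iPr)2 (2.1 equiv), THF–toluene, −78 °C; then 3, −78 → −30 °C; aq. NH4Cl
Reagents that add atoms: none
Why: Kinetic deprotonation of the vinylogous ester occurs at the α' methylene (future C10), and Claisen-type C-acylation of the lithium enolate by the chloroformate gives the β-keto ester, whose acidic proton is taken up by the second equivalent of base.

**Step 3**
Reactants: 4 allyl 4-isobutoxy-3-methyl-2-oxocyclohex-3-ene-1-carboxylate
Product: 5 allyl 4-isobutoxy-1,3-dimethyl-2-oxocyclohex-3-ene-1-carboxylate (racemic)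
Conditions: MeI, Cs2CO3, MeCN, 50 °C
Reagents that add atoms: iodomethane, CI
Why: SN2 alkylation of the stabilised β-keto ester enolate builds the fully substituted carbon as a racemate, which does not matter because this stereocentre is erased in the next step.

**Step 4**
Reactants: 5 allyl 4-isobutoxy-1,3-dimethyl-2-oxocyclohex-3-ene-1-carboxylate
Product: 6 (R)-6-allyl-3-isobutoxy-2,6-dimethylcyclohex-2-en-1-one
Conditions: Pd2(dba)3 (2.5 mol%), (R)-t-BuPHOX [(R)-4-tert-butyl-2-(2-diphenylphosphinophenyl)-4,5-dihydrooxazole] (6.25 mol%), toluene, 30 °C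
Reagents that add atoms: none
Why: In this decarboxylative asymmetric allylic alkylation, zerovalent palladium ionises the allyl ester and loss of CO2 gives the same achiral enolate/π-allyl pair from both enantiomers of 5, and the (R)-ligand, the mirror image of the one that gives (S)-2-allyl-2-methylcyclohexanone, should direct C–C bond formation to the enolate face that makes C10 R.

**Step 5**
Reactants: 6 (R)-6-allyl-3-isobutoxy-2,6-dimethylcyclohex-2-en-1-one
Product: 8 (R)-4-allyl-2,4-dimethylcyclohex-2-en-1-one, via allylic alcohol 7 (not isolated)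
Conditions: LiAlH4, Et2O, 0 °C; then 10% aq. HCl, 0 → 23 °C
Reagents that add atoms: water, O
Why: In this Stork–Danheiser transposition, 1,2-reduction of the vinylogous ester followed by acid hydrolysis of the enol ether and loss of water moves the carbonyl group to C3 and the olefin to C4=C5 without touching the quaternary C10.

**Step 6**
Reactants: 8 (R)-4-allyl-2,4-dimethylcyclohex-2-en-1-one
Product: 9 (1S,4R)-4-allyl-2,4-dimethylcyclohex-2-en-1-ol (hydroxyl β, cis to the C10 methyl group)
Conditions: (R)-Me-CBS oxazaborolidine (20 mol%), catecholborane, toluene, −78 °C; then MeOH, aq. NaOH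
Reagents that add atoms: none
Why: In this Corey–Bakshi–Shibata reduction the α-methylated olefinic flank acts as the large group, so the (R)-oxazaborolidine should give the 3S (β) alcohol under reagent control, while catecholborane at low temperature leaves the allyl group unhydroborated and material from the minor enantiomer of 8 emerges as a separable diastereomer.

**Step 7**
Reactants: 10 3-hydroxy-3-methylbutan-2-one
Product: 11 3,3-dimethoxy-2-methylbutan-2-ol
Conditions: HC(OMe)3, MeOH, p-TsOH·H2O (cat.), 23 °C; then Et3N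
Reagents that add atoms: trimethyl orthoformate, COC(OC)OC
Why: Acid-catalysed ketalisation driven by the orthoformate as water scavenger is routine for methyl ketones and leaves the tertiary alcohol free.

**Step 8**
Reactants: 9 (1S,4R)-4-allyl-2,4-dimethylcyclohex-2-en-1-ol; 11 3,3-dimethoxy-2-methylbutan-2-ol
Product: 13 1-[(1R,6R)-6-allyl-2,6-dimethylcyclohex-2-en-1-yl]-3-hydroxy-3-methylbutan-2-one, via allyl vinyl ether 12 (not isolated)
Conditions: 11 (5 equiv), 2,4-dinitrophenol (10 mol%), toluene, 110 °C, MeOH distilled off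
Reagents that add atoms: none
Why: In this ketal Claisen rearrangement, acid-catalysed exchange and loss of methanol (possible only towards the methyl side of 11) give 12, whose [3,3]-sigmatropic shift is suprafacial on the ring, so the β C3–O bond is traded for a β C5–C6 bond (C5 R, trans to the allyl arm on C10) while the olefin moves to C3=C4.

**Step 9**
Reactants: 13 1-[(1R,6R)-6-allyl-2,6-dimethylcyclohex-2-en-1-yl]-3-hydroxy-3-methylbutan-2-one
Product: 14 1-[(1R,6R)-6-allyl-2,6-dimethylcyclohex-2-en-1-yl]-3-methyl-3-(triethylsilyloxy)butan-2-one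
Conditions: Et3SiOTf, 2,6-lutidine, CH2Cl2, −78 → 0 °C
Reagents that add atoms: triethylsilyl trifluoromethanesulfonate, CC[Si](CC)(CC)OS(=O)(=O)C(F)(F)F
Why: Silylation of a tertiary alcohol with a silyl triflate and a hindered pyridine base is standard, and the triethylsilyl ether is chosen because it should outlast the aqueous oxidations and amine bases ahead yet fall to fluoride at the end.

**Step 10**
Reactants: 14 1-[(1R,6R)-6-allyl-2,6-dimethylcyclohex-2-en-1-yl]-3-methyl-3-(triethylsilyloxy)butan-2-one
Product: 16 2-{(1R,2R)-1,3-dimethyl-2-[3-methyl-2-oxo-3-(triethylsilyloxy)butyl]cyclohex-3-en-1-yl}acetaldehyde, via vicinal diol 15 (not isolated)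
Conditions: OsO4 (2 mol%), NaIO4 (4 equiv), 2,6-lutidine (2 equiv), 1,4-dioxane–H2O (3:1), 0 → 23 °C, stopped at consumption of 14
Reagents that add atoms: osmium tetroxide, O=[Os](=O)(=O)=O (catalytic oxygen carrier); sodium periodate, [Na+].[O-]I(=O)(=O)=O; water, O
Why: In this Lemieux–Johnson cleavage, osmylation should favour the unhindered monosubstituted olefin over the ring olefin, which is flanked by the C4 methyl group and the branched C5, after which periodate cuts diol 15 and 2,6-lutidine curbs over-oxidation.

**Step 11**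
Reactants: 16 2-{(1R,2R)-1,3-dimethyl-2-[3-methyl-2-oxo-3-(triethylsilyloxy)butyl]cyclohex-3-en-1-yl}acetaldehyde
Product: 18 7α-hydroxy-11-(triethylsilyloxy)eudesm-3-en-8-one [(3S,4aR,8aR)-3-hydroxy-5,8a-dimethyl-3-[2-(triethylsilyloxy)propan-2-yl]-3,4,4a,7,8,8a-hexahydronaphthalen-2(1H)-one]
Conditions: 2-(pentafluorophenyl)-6,7-dihydro-5H-pyrrolo[2,1-c][1,2,4]triazol-2-ium tetrafluoroborate (20 mol%), DBU (15 mol%), THF (0.05 M), argon, 23 → 45 °C
Reagents that add atoms: none
Why: The carbene freed from the triazolium salt adds to the open C8 aldehyde and a proton shift gives the enaminol (Breslow intermediate), an acyl anion equivalent at C8 that attacks the C7 carbonyl carbon, after which proton transfer and expulsion of the carbene release the α-ketol. The closest known reaction type is the intramolecular crossed aldehyde–ketone benzoin cyclisation under azolium carbene catalysis, which turns aliphatic keto aldehydes into six-membered tertiary α-ketols. Ring B (C5–C6–C7–C8–C9–C10) closes in a 6-exo-trig mode, with the carbonyl oxygen of C7 outside the new ring and the two arms held trans-diequatorial on ring A by C5 and C10. The one new stereocentre, C7, is set by a chair-like transition state in which the bulky C(CH3)2OSiEt3 group lies equatorial (β) and the new hydroxyl axial (α, 7S), and the reversibility of the addition should drain material towards this more stable epimer. The required donor/acceptor selectivity is built into 16, because a ketone cannot form the enaminol and the inductive pull of the α-silyloxy group offsets the steric shielding of the C7 carbonyl group. Keeping DBU below the azolium loading leaves little free base and so holds back the competing five-ring aldol closures (C6 to C8, C9 to C7), while the silyl ether blocks retro-aldol loss of acetone from the product.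

**Step 12**
Reactants: 18 7α-hydroxy-11-(triethylsilyloxy)eudesm-3-en-8-one
Product: 19 3α,4α,7α-trihydroxy-11-(triethylsilyloxy)eudesman-8-one (3R,4S,5R,7S,10R)
Conditions: OsO4 (5 mol%), NMO (2 equiv), acetone–H2O (5:1), 23 °C; aq. Na2SO3
Reagents that add atoms: osmium tetroxide, O=[Os](=O)(=O)=O (catalytic oxygen carrier); N-methylmorpholine N-oxide, C[N+]1([O-])CCOCC1; water, O
Why: In this catalytic OsO4/NMO syn-dihydroxylation, the axial C10 methyl group shields the β face of the trans-fused Δ3 olefin, so the reagent should add from the α face and set C3 (R) and C4 (S) together as the cis 3α,4α-diol.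

**Step 13**
Reactants: 20 angelic acid [(Z)-2-methylbut-2-enoic acid]
Product: 21 (Z)-2-methylbut-2-en-1-ol
Conditions: LiAlH4, Et2O, 0 → 23 °C; then H2O, aq. NaOH
Reagents that add atoms: none
Why: Hydride reduction of the alkyl-substituted α,β-unsaturated acid stops at the allylic alcohol and, being free of acid and heat, should keep the Z geometry.

**Step 14**
Reactants: 21 (Z)-2-methylbut-2-en-1-ol
Product: 22 [(2R,3S)-2,3-dimethyloxiran-2-yl]methanol
Conditions: Ti(OiPr)4 (10 mol%), D-(−)-diisopropyl tartrate (12 mol%), t-BuOOH (decane solution), 4 Å molecular sieves, CH2Cl2, −20 °C; non-aqueous work-up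
Reagents that add atoms: tert-butyl hydroperoxide, CC(C)(C)OO
Why: In this Sharpless asymmetric epoxidation the syn oxygen transfer keeps the C3' methyl group cis to the CH2OH group, and D-(−)-tartrate is the ligand enantiomer that turns Z-configured allylic alcohols into 2R,3S epoxy alcohols, so C2' and C3' are set together.

**Step 15**
Reactants: 22 [(2R,3S)-2,3-dimethyloxiran-2-yl]methanol
Product: 23 (2S,3S)-2,3-epoxy-2-methylbutanoic acid [(2S,3S)-epoxyangelic acid]
Conditions: RuCl3·xH2O (2 mol%), NaIO4 (4 equiv), MeCN–EtOAc–H2O, 0 → 23 °C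
Reagents that add atoms: sodium periodate, [Na+].[O-]I(=O)(=O)=O (oxygen passed on through RuO4); water, O
Why: RuO4-catalysed oxidation takes primary epoxy alcohols to epoxy acids without opening the ring or touching either stereocentre, and the change of the C2' descriptor from R to S reflects only the new substituent priorities.

**Step 16**
Reactants: 19 3α,4α,7α-trihydroxy-11-(triethylsilyloxy)eudesman-8-one; 23 (2S,3S)-2,3-epoxy-2-methylbutanoic acid
Product: 25 3α-[(2S,3S)-2,3-epoxy-2-methylbutanoyloxy]-4α,7α-dihydroxy-11-(triethylsilyloxy)eudesman-8-one, via mixed anhydride 24 (not isolated)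
Conditions: 23, 2,4,6-trichlorobenzoyl chloride, Et3N, toluene, 23 °C; then 19, DMAP, toluene, 23 → 45 °C
Reagents that add atoms: 2,4,6-trichlorobenzoyl chloride, O=C(Cl)c1c(Cl)cc(Cl)cc1Cl (its acyl group is held in 24 and leaves again)
Why: In this Yamaguchi esterification, DMAP picks the epoxyacyl carbonyl group of 24 because the aroyl carbonyl group is screened by two ortho chlorine atoms, and the acylpyridinium ion should meet only the single secondary hydroxyl (axial 3α-OH), since the hydroxyls at C4 and C7 are tertiary and C11 is silylated.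

**Step 17**
Reactants: 25 3α-[(2S,3S)-2,3-epoxy-2-methylbutanoyloxy]-4α,7α-dihydroxy-11-(triethylsilyloxy)eudesman-8-one
Product: 26 3α-[(2S,3S)-2,3-epoxy-2-methylbutanoyloxy]-4α,7α,11-trihydroxyeudesman-8-one (CNP0145407.1)
Conditions: HF·pyridine, pyridine, THF, 0 → 23 °C
Reagents that add atoms: none
Why: Fluoride-driven Si–O cleavage under buffered, weakly acidic conditions is a standard desilylation that should spare the epoxy ester and avoids the base that could trigger retro-aldol loss of acetone or α-ketol rearrangement.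

**Compound list**
1 | 2-methylcyclohexane-1,3-dione | CC1C(=O)CCCC1=O | starting material
2 | 3-isobutoxy-2-methylcyclohex-2-en-1-one | CC1=C(OCC(C)C)CCCC1=O | intermediate
3 | allyl chloroformate | C=CCOC(Cl)=O | starting material
4 | allyl 4-isobutoxy-3-methyl-2-oxocyclohex-3-ene-1-carboxylate (racemic) | CC1=C(OCC(C)C)CCC(C(=O)OCC=C)C1=O | intermediate
5 | allyl 4-isobutoxy-1,3-dimethyl-2-oxocyclohex-3-ene-1-carboxylate (racemic) | CC1=C(OCC(C)C)CCC(C)(C(=O)OCC=C)C1=O | intermediate
6 | (R)-6-allyl-3-isobutoxy-2,6-dimethylcyclohex-2-en-1-one | CC1=C(OCC(C)C)CC[C@](C)(CC=C)C1=O | intermediate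
7 | (6R)-6-allyl-3-isobutoxy-2,6-dimethylcyclohex-2-en-1-ol (carbinol epimers) | CC1=C(OCC(C)C)CC[C@](C)(CC=C)C1O | intermediate (not isolated)
8 | (R)-4-allyl-2,4-dimethylcyclohex-2-en-1-one | O=C1CC[C@](C)(CC=C)C=C1C | intermediate
9 | (1S,4R)-4-allyl-2,4-dimethylcyclohex-2-en-1-ol | O[C@H]1CC[C@](C)(CC=C)C=C1C | intermediate
10 | 3-hydroxy-3-methylbutan-2-one | CC(=O)C(C)(C)O | starting material
11 | 3,3-dimethoxy-2-methylbutan-2-ol | COC(C)(OC)C(C)(C)O | intermediate
12 | 3-{[(1S,4R)-4-allyl-2,4-dimethylcyclohex-2-en-1-yl]oxy}-2-methylbut-3-en-2-ol | C=C(O[C@H]1CC[C@](C)(CC=C)C=C1C)C(C)(C)O | intermediate (not isolated)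
13 | 1-[(1R,6R)-6-allyl-2,6-dimethylcyclohex-2-en-1-yl]-3-hydroxy-3-methylbutan-2-one | CC1=CCC[C@](C)(CC=C)[C@H]1CC(=O)C(C)(C)O | intermediate
14 | 1-[(1R,6R)-6-allyl-2,6-dimethylcyclohex-2-en-1-yl]-3-methyl-3-(triethylsilyloxy)butan-2-one | CC1=CCC[C@](C)(CC=C)[C@H]1CC(=O)C(C)(C)O[Si](CC)(CC)CC | intermediate
15 | 1-[(1R,6R)-6-(2,3-dihydroxypropyl)-2,6-dimethylcyclohex-2-en-1-yl]-3-methyl-3-(triethylsilyloxy)butan-2-one (carbinol epimers) | CC1=CCC[C@](C)(CC(O)CO)[C@H]1CC(=O)C(C)(C)O[Si](CC)(CC)CC | intermediate (not isolated)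
16 | 2-{(1R,2R)-1,3-dimethyl-2-[3-methyl-2-oxo-3-(triethylsilyloxy)butyl]cyclohex-3-en-1-yl}acetaldehyde | CC1=CCC[C@](C)(CC=O)[C@H]1CC(=O)C(C)(C)O[Si](CC)(CC)CC | intermediate (key-step precursor)
18 | 7α-hydroxy-11-(triethylsilyloxy)eudesm-3-en-8-one | CC1=CCC[C@]2(C)CC(=O)[C@@](O)(C(C)(C)O[Si](CC)(CC)CC)C[C@@H]12 | intermediate (key-step product)
19 | 3α,4α,7α-trihydroxy-11-(triethylsilyloxy)eudesman-8-one | O[C@@H]1CC[C@]2(C)CC(=O)[C@@](O)(C(C)(C)O[Si](CC)(CC)CC)C[C@H]2[C@]1(C)O | intermediate
20 | angelic acid | C/C=C(/C)C(=O)O | starting material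
21 | (Z)-2-methylbut-2-en-1-ol | C/C=C(/C)CO | intermediate
22 | [(2R,3S)-2,3-dimethyloxiran-2-yl]methanol | C[C@@H]1O[C@]1(C)CO | intermediate
23 | (2S,3S)-2,3-epoxy-2-methylbutanoic acid | C[C@@H]1O[C@]1(C)C(=O)O | intermediate
24 | (2S,3S)-2,3-epoxy-2-methylbutanoic 2,4,6-trichlorobenzoic anhydride | C[C@@H]1O[C@]1(C)C(=O)OC(=O)c1c(Cl)cc(Cl)cc1Cl | intermediate (not isolated)
25 | 3α-[(2S,3S)-2,3-epoxy-2-methylbutanoyloxy]-4α,7α-dihydroxy-11-(triethylsilyloxy)eudesman-8-one | C[C@@H]1O[C@]1(C)C(=O)O[C@@H]1CC[C@]2(C)CC(=O)[C@@](O)(C(C)(C)O[Si](CC)(CC)CC)C[C@H]2[C@]1(C)O | intermediate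
26 | 3α-[(2S,3S)-2,3-epoxy-2-methylbutanoyloxy]-4α,7α,11-trihydroxyeudesman-8-one (CNP0145407.1) | C[C@@H]1O[C@]1(C)C(=O)O[C@@H]1CC[C@]2(C)CC(=O)[C@@](O)(C(C)(C)O)C[C@H]2[C@]1(C)O | target

Number 17 is not assigned, because the carbene-bound enaminol of step 11 belongs to the catalytic cycle.

Total step count: 17. Longest linear sequence: 13 (steps 1–6, 8–12, 16, 17).

**Steps most likely to fail**

**Step 11.** Addition of the enaminol to the neopentyl-type C7 ketone may be slow, so base-mediated aldol closure or self-condensation of the aldehyde could overtake ring closure. The fallback forms the same C7–C8 bond by reductive coupling and sets out from 16.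
- SmI2 (2.5 equiv), t-BuOH, THF, −78 °C reduces the aldehyde first. The ketyl radical then closes onto the ketone in an intramolecular pinacol coupling.
- Samarium chelation favours the cis diol with the bulky group equatorial, giving 11-(triethylsilyloxy)eudesm-3-ene-7α,8α-diol F1.
- Parikh–Doering oxidation (SO3·pyridine, DMSO, Et3N, CH2Cl2, 0 °C) of the only secondary hydroxyl comes back to the route at 18.

**Step 8.** The allylic alcohol may ionise or dehydrate under hot acidic conditions, and the sigmatropic shift onto a carbon next to the quaternary C10 may be sluggish. The fallback sets out from 9 and replaces the acid-catalysed ketal exchange by a neutral rearrangement followed by build-up of the ketol.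
- Eschenmoser–Claisen rearrangement (N,N-dimethylacetamide dimethyl acetal, xylene, 140 °C, same suprafacial transfer) should give 2-[(1R,6R)-6-allyl-2,6-dimethylcyclohex-2-en-1-yl]-N,N-dimethylacetamide F2.
- Isopropenyllithium (from 2-bromopropene and t-BuLi, THF, −78 °C) converts the amide into 1-[(1R,6R)-6-allyl-2,6-dimethylcyclohex-2-en-1-yl]-3-methylbut-3-en-2-one F3.
- Mukaiyama-type reductive α-hydroxylation of the enone (Mn(dpm)3 with dpm = dipivaloylmethanate, cat., PhSiH3, O2, i-PrOH, 0 °C; then P(OEt)3) comes back to the route at 13.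

**Step 10.** Site selectivity may be poor, with osmylation of the ring olefin competing with that of the allyl group. The fallback sets out from 8, where the only other olefin is the electron-poor enone, and moves the cleavage ahead of the rearrangement.
- Ozonolysis (O3, CH2Cl2–MeOH, −78 °C; Me2S) should give (R)-2-(1,3-dimethyl-4-oxocyclohex-2-en-1-yl)acetaldehyde F4.
- HC(OMe)3, MeOH and p-TsOH (cat.) mask the aldehyde as (R)-4-(2,2-dimethoxyethyl)-2,4-dimethylcyclohex-2-en-1-one F5.
- Reduction as in step 6 gives (1S,4R)-4-(2,2-dimethoxyethyl)-2,4-dimethylcyclohex-2-en-1-ol F6.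
- Rearrangement with 11 as in step 8 gives 1-[(1R,6R)-6-(2,2-dimethoxyethyl)-2,6-dimethylcyclohex-2-en-1-yl]-3-hydroxy-3-methylbutan-2-one F7.
- Et3SiOTf/2,6-lutidine silylates the carbinol to 1-[(1R,6R)-6-(2,2-dimethoxyethyl)-2,6-dimethylcyclohex-2-en-1-yl]-3-methyl-3-(triethylsilyloxy)butan-2-one F8.
- An excess of the same reagent pair followed by water unmasks the aldehyde without loss of the silyl ether, coming back to the route at 16.

**Further compounds**
F1 | step 11 | 11-(triethylsilyloxy)eudesm-3-ene-7α,8α-diol | CC1=CCC[C@]2(C)C[C@H](O)[C@@](O)(C(C)(C)O[Si](CC)(CC)CC)C[C@@H]12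
F2 | step 8 | 2-[(1R,6R)-6-allyl-2,6-dimethylcyclohex-2-en-1-yl]-N,N-dimethylacetamide | CC1=CCC[C@](C)(CC=C)[C@H]1CC(=O)N(C)C
F3 | step 8 | 1-[(1R,6R)-6-allyl-2,6-dimethylcyclohex-2-en-1-yl]-3-methylbut-3-en-2-one | CC1=CCC[C@](C)(CC=C)[C@H]1CC(=O)C(C)=C
F4 | step 10 | (R)-2-(1,3-dimethyl-4-oxocyclohex-2-en-1-yl)acetaldehyde | O=C1CC[C@](C)(CC=O)C=C1C
F5 | step 10 | (R)-4-(2,2-dimethoxyethyl)-2,4-dimethylcyclohex-2-en-1-one | O=C1CC[C@](C)(CC(OC)OC)C=C1C
F6 | step 10 | (1S,4R)-4-(2,2-dimethoxyethyl)-2,4-dimethylcyclohex-2-en-1-ol | O[C@H]1CC[C@](C)(CC(OC)OC)C=C1C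
F7 | step 10 | 1-[(1R,6R)-6-(2,2-dimethoxyethyl)-2,6-dimethylcyclohex-2-en-1-yl]-3-hydroxy-3-methylbutan-2-one | CC1=CCC[C@](C)(CC(OC)OC)[C@H]1CC(=O)C(C)(C)O
F8 | step 10 | 1-[(1R,6R)-6-(2,2-dimethoxyethyl)-2,6-dimethylcyclohex-2-en-1-yl]-3-methyl-3-(triethylsilyloxy)butan-2-one | CC1=CCC[C@](C)(CC(OC)OC)[C@H]1CC(=O)C(C)(C)O[Si](CC)(CC)CC
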